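The bicyclic core is cut across ring A at C1–C10 and C4–C5, a retro-Diels–Alder disconnection. Ring B (C5–C10) carries its two methyl groups at C8 and C10, on either side of C9, and an olefin at C7=C8. This array maps atom for atom onto 2,6-dimethyl-1,4-benzoquinone, while C1–C4 plus the C4 methyl are a 2-silyloxypenta-1,3-diene. One catalytic enantioselective cycloaddition closes ring A, sets the quaternary C10 in absolute form and leaves distinct handles at C2, C6 and C9. C5, C9 and C4 are then relayed from C10 by two dissolving-metal reductions and a suprafacial [2,3]-shift. The precursors are the commercial quinone and a one-step diene.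

Key step: step 2

Remark (numbering): labdane numbering is used for all intermediates; β is the face of the C10 methyl, α the opposite face; C19 is the 4β-CH2O group.
Remark (assumption on catalyst sense): the (R)-oxazaborolidinium is assigned by analogy with its known facial preference for s-trans C=C–C=O units held by an α-C–H···O contact; if the sense proved opposite, the equally available (S)-catalyst would be used.
Remark (diene design): C4 of the diene carries only the methyl group and the enol ether is TBS. An alkoxy group at C4 would be lost by β-elimination as soon as C5 is deprotonated and would leave C5–H doubly activated. A TMS ether would feed an achiral silyl-triflimide background reaction. The C3=C4 olefin is therefore introduced later, in step 7.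

Step 1
Reactants: 1 (E)-pent-3-en-2-one
Product: 2 (E)-2-(tert-butyldimethylsilyloxy)penta-1,3-diene
Conditions: TBSOTf, Et3N, Et2O, 0 °C
Reagents that add atoms: tert-butyldimethylsilyl triflate, CC(C)(C)[Si](C)(C)OS(=O)(=O)C(F)(F)F
Why: Soft enolisation and O-silylation (silyl triflate/amine) removes a proton from the acetyl methyl group and should give the cross-conjugated 2-silyloxy diene with the E-olefin untouched.

Step 2
Reactants: 2 (E)-2-(tert-butyldimethylsilyloxy)penta-1,3-diene; 3 2,6-dimethyl-1,4-benzoquinone
Product: 4 cis-fused endo adduct (6,9-dione; C7=C8; C2 TBS enol ether; 4α-Me 5β-H 10β-Me)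
Conditions: (3aR)-1-(2-methylphenyl)-3,3-diphenyltetrahydro-1H,3H-pyrrolo[1,2-c][1,3,2]oxazaborole (20 mol %), (CF3SO2)2NH (18 mol %), CH2Cl2, −78 °C
Reagents that add atoms: none
Why: This is a concerted but asynchronous endo [4+2] cycloaddition in which the cationic boron binds the unhindered, more basic C6 carbonyl of 3 (syn to C5–H), so the methyl-bearing C10 becomes the most electrophilic carbon and is attacked by the nucleophilic CH2 terminus (C1) of 2 while C4 closes onto C5. The closest known reaction type is the oxazaborolidinium-catalysed enantioselective Diels–Alder reaction of substituted 1,4-benzoquinones with 2-silyloxy-1,3-dienes, and Lewis-acid-directed regiocontrol with 2,6-dimethylbenzoquinone is likewise established. Ring A closes as the six-membered cycloaddition ring by suprafacial addition to both partners, which makes the ring fusion cis. C10 is fixed by the catalyst, whose aryl group shields one quinone face; C5 (5β-H) follows from suprafacial addition and C4 (4α-methyl) from the endo rule with the E-diene, and both are erased later. The step needs regio-, site- and enantioselectivity: both donor groups of 2 (2-silyloxy, 4-methyl) make C1 the nucleophilic end, the two quinone C=C bonds are equivalent by symmetry, and the bulky TBS group should suppress the achiral silyl-cation pathway.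

Step 3
Reactants: 4 cis-fused endo adduct
Product: 6 C6 dienyl triflate (C5=C6–OTf; C7=C8; 9-one), via potassium enolate 5 (not isolated)
Conditions: KN(SiMe3)2, THF, −78 °C; PhNTf2, −78 to 0 °C
Reagents that add atoms: N-phenylbis(trifluoromethanesulfonimide), O=S(=O)(N(c1ccccc1)S(=O)(=O)C(F)(F)F)C(F)(F)F
Why: Kinetic enolate O-triflation is regiochemically unambiguous because C5–H is the only α-hydrogen of the C6 ketone (C7 is vinylic, C9 has no α-hydrogen), and it deliberately erases the C5 centre of the adduct.

Step 4
Reactants: 6 C6 dienyl triflate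
Product: 7 linear dienone (C5=C6–C7=C8–C9=O)
Conditions: Pd(OAc)2 (5 mol %), PPh3 (10 mol %), HCO2H, Et3N, DMF, 60 °C
Reagents that add atoms: none
Why: Palladium-catalysed formate hydrogenolysis of an enol triflate (oxidative addition, decarboxylation of formate, reductive elimination) replaces C6–O by C6–H in an amine-buffered medium that should spare the silyl enol ether and the enone.

Step 5
Reactants: 7 linear dienone
Product: 10 trans-fused enone (5α-H; C7=C8–C9=O), via lithium dienolate 8 (not isolated), via deconjugated enone 9 (not isolated)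
Conditions: Li, t-BuOH (1 equiv), NH3–THF, −78 °C; isoprene, NH4Cl; then 1,8-diazabicyclo[5.4.0]undec-7-ene (DBU), CH2Cl2, rt
Reagents that add atoms: none
Why: In this dissolving-metal 1,6-reduction of a linear dienone the reduced π system is protonated at its δ terminus C5 along the axial line on the α face, opposite the C10 methyl (trans fusion), the dienolate takes up a proton at C8 on quench, and base-mediated conjugation restores the C7=C8 enone.

Step 6
Reactants: 10 trans-fused enone; 11 2-(2-bromoethyl)-1,3-dioxolane
Product: 13 9β-hydroxy-9α-[2-(1,3-dioxolan-2-yl)ethyl] tertiary allylic alcohol, via Grignard reagent 12 (not isolated)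
Conditions: 11, Mg, THF, 25 °C; CeCl3, THF, −78 °C; then 10, −78 to 0 °C; aq NH4Cl
Reagents that add atoms: none
Why: Cerium-chloride-promoted Grignard 1,2-addition overcomes hindrance and enolisation at C9, and axial attack from the α face anti to the C10 methyl should give the 9β-alcohol, a centre that disappears again in step 13.

Step 7
Reactants: 13 tertiary allylic alcohol
Product: 14 ring A enone (C2=O; C3=C4)
Conditions: Pd(OAc)2 (1.1 equiv), MeCN, 25–40 °C
Reagents that add atoms: none
Why: In the Saegusa–Ito oxidation silyl-to-palladium exchange gives the C3 palladium enolate, which can lose only the C4 hydrogen by β-hydride elimination because C1 adjoins the quaternary C10, so one enone regioisomer should form and the C4 centre of the adduct vanishes.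

Step 8
Reactants: 14 ring A enone
Product: 15 2β-allylic alcohol (2β,9β-diol)
Conditions: LiBH(s-Bu)3 (2.2 equiv), THF, −78 °C
Reagents that add atoms: none
Why: 1,2-Reduction of a β,β-disubstituted enone by a bulky borohydride should occur from the α face because the axial C10 methyl blocks the β face, which sets the pseudoaxial 2β-alcohol.

Step 9
Reactants: 15 2β-allylic alcohol
Product: 16 2β-(tributylstannylmethyl) ether
Conditions: KH, Bu3SnCH2I, THF, 0 °C to rt
Reagents that add atoms: tributyl(iodomethyl)stannane, CCCC[Sn](CI)(CCCC)CCCC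
Why: Williamson etherification should take place only at the secondary C2 alkoxide, since the C9 alkoxide is flanked by two fully substituted carbons.

Step 10
Reactants: 16 2β-(tributylstannylmethyl) ether
Product: 18 19-hydroxy-2,7-diene (4β-CH2OH; 4α-Me), via dilithiated ether 17 (not isolated)
Conditions: n-BuLi (2.5 equiv), THF, −78 to −20 °C
Reagents that add atoms: none
Why: In the Still–Wittig [2,3]-sigmatropic rearrangement tin–lithium exchange gives the lithiomethyl ether, which delivers its CH2O unit suprafacially from the 2β oxygen to the β face of C4, setting the quaternary centre (axial 19-CH2OH, equatorial methyl) and moving the olefin to C2=C3.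

Step 11
Reactants: 18 19-hydroxy-2,7-diene
Product: 19 9β,19-diol bearing a saturated ring A
Conditions: 2-nitrobenzenesulfonohydrazide, Et3N, CH2Cl2, rt
Reagents that add atoms: none
Why: Diimide reduction (concerted syn transfer of H2) should select the cis-disubstituted C2=C3 bond over the trisubstituted C7=C8 bond and cannot hydrogenolyse the allylic C9–O bond.

Step 12
Reactants: 19 9β,19-diol
Product: 20 19-O-TBS ether
Conditions: TBSCl, imidazole, DMF, rt
Reagents that add atoms: tert-butyldimethylsilyl chloride, CC(C)(C)[Si](C)(C)Cl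
Why: Imidazole-mediated silylation should protect only the primary C19 hydroxyl, the tertiary C9 hydroxyl being inert under these conditions.

Step 13
Reactants: 20 19-O-TBS ether
Product: 21 8-en-7-one
Conditions: pyridinium chlorochromate, 4 Å molecular sieves, CH2Cl2, rt
Reagents that add atoms: pyridinium chlorochromate, [O-][Cr](=O)(=O)Cl.c1cc[nH+]cc1
Why: In the Babler–Dauben oxidative transposition the chromate ester of the tertiary allylic alcohol shifts by a [3,3] process from C9 to C7 and is oxidised there, giving the C7 ketone conjugated to the tetrasubstituted C8=C9 bond.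

Step 14
Reactants: 21 8-en-7-one
Product: 23 C7 enol triflate (9α-H), via lithium enolate 22 (not isolated)
Conditions: Li, t-BuOH (1 equiv), NH3–THF, −78 °C; isoprene; NH3 evaporated; PhNTf2, THF, 0 °C to rt
Reagents that add atoms: N-phenylbis(trifluoromethanesulfonimide), O=S(=O)(N(c1ccccc1)S(=O)(=O)C(F)(F)F)C(F)(F)F
Why: In this dissolving-metal enone reduction with regiospecific enolate trapping, C9 is protonated axially from the α face anti to the C10 methyl, so the side chain becomes equatorial (9β), and the C7(8) enolate is fixed as the triflate exactly where the olefin is needed.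

Step 15
Reactants: 23 C7 enol triflate
Product: 24 labd-7-ene acetal
Conditions: Pd(OAc)2 (5 mol %), PPh3 (10 mol %), HCO2H, Et3N, DMF, 60 °C
Reagents that add atoms: none
Why: Palladium-catalysed formate hydrogenolysis of the enol triflate gives the C7=C8 olefin without positional isomerisation and leaves silyl ether and acetal intact.

Step 16
Reactants: 24 labd-7-ene acetal
Product: 25 C13 aldehyde
Conditions: pyridinium p-toluenesulfonate, acetone–H2O, 55 °C
Reagents that add atoms: water, O
Why: Mildly acid-catalysed acetal hydrolysis should free the aldehyde while the neopentyl TBS ether and the trisubstituted olefin survive.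

Step 17
Reactants: 25 C13 aldehyde
Product: 26 terminal alkyne (C13≡C14)
Conditions: dimethyl (1-diazo-2-oxopropyl)phosphonate, K2CO3, MeOH, rt
Reagents that add atoms: dimethyl (1-diazo-2-oxopropyl)phosphonate, COP(=O)(OC)C(=[N+]=[N-])C(C)=O
Why: The Ohira–Bestmann variant of the Seyferth–Gilbert homologation converts the non-epimerisable aldehyde into the alkyne by olefination, loss of N2 and 1,2-hydride shift, adding C14.

Step 18
Reactants: 26 terminal alkyne
Product: 28 allyl alkynoate, via lithium acetylide 27 (not isolated)
Conditions: n-BuLi, THF, −78 °C; ClCO2CH2CH=CH2, −78 to 0 °C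
Reagents that add atoms: allyl chloroformate, C=CCOC(=O)Cl
Why: Acylation of the lithium acetylide by a chloroformate installs C15 as an ester that can later be removed without touching a tiglate.

Step 19
Reactants: 28 allyl alkynoate
Product: 29 allyl (13Z)-enoate
Conditions: Me2CuLi (from CuI and MeLi), THF, −78 °C; NH4Cl–MeOH quench at −78 °C
Reagents that add atoms: lithium dimethylcuprate, [Li+].C[Cu-]C
Why: Syn carbocupration of the alkynoate places methyl and copper on the same side, and protonation with retention at low temperature leaves C12 cis to the ester, which is the required 13Z geometry.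

Step 20
Reactants: 29 allyl (13Z)-enoate
Product: 30 19-alcohol
Conditions: HF·pyridine, pyridine, THF, 0 °C to rt
Reagents that add atoms: none
Why: Buffered fluoride-mediated desilylation frees the C19 hydroxyl without affecting the allyl ester, the Z-enoate or the C7=C8 olefin.

Step 21
Reactants: 30 19-alcohol; 31 tigloyl chloride
Product: 32 19-tiglate allyl ester
Conditions: Et3N, 4-(dimethylamino)pyridine (20 mol %), CH2Cl2, rt to 40 °C
Reagents that add atoms: none
Why: Nucleophile-catalysed acylation through the acylpyridinium ion should esterify the hindered neopentyl alcohol, and the E geometry of the thermodynamically preferred tiglate is brought in by 31.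

Step 22
Reactants: 32 19-tiglate allyl ester
Product: 33 (13Z)-19-tigloyloxylabda-7,13-dien-15-oic acid
Conditions: Pd(PPh3)4 (5 mol %), morpholine, THF, rt
Reagents that add atoms: none
Why: In this Tsuji–Trost-type deallylation zerovalent palladium ionises only the allyl ester to a π-allyl complex that morpholine captures, so the acid is released under neutral conditions that leave the tiglate and both olefin geometries unchanged.

Compound list
1 | (E)-pent-3-en-2-one | C/C=C/C(C)=O | starting material
2 | (E)-2-(tert-butyldimethylsilyloxy)penta-1,3-diene | C=C(O[Si](C)(C)C(C)(C)C)/C=C/C | intermediate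
3 | 2,6-dimethyl-1,4-benzoquinone | CC1=CC(=O)C=C(C)C1=O | starting material
4 | cis-fused endo adduct: 6,9-dione, C7=C8, C2=C3 TBS enol ether, 4α-methyl, 5β-H, 10β-methyl | C[C@@H]1C=C(O[Si](C)(C)C(C)(C)C)C[C@]2(C)C(=O)C(C)=CC(=O)[C@H]12 | intermediate
5 | potassium C5(6)-enolate of 4 | C[C@@H]1C=C(O[Si](C)(C)C(C)(C)C)C[C@]2(C)C(=O)C(C)=CC([O-])=C12.[K+] | intermediate
6 | C6 dienyl triflate: C5=C6(OTf), C7=C8, 9-one | C[C@@H]1C=C(O[Si](C)(C)C(C)(C)C)C[C@]2(C)C(=O)C(C)=CC(OS(=O)(=O)C(F)(F)F)=C12 | intermediate
7 | linear dienone: C5=C6–C7=C8–C9=O | C[C@@H]1C=C(O[Si](C)(C)C(C)(C)C)C[C@]2(C)C(=O)C(C)=CC=C12 | intermediate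
8 | lithium dienolate: C9–OLi, C8=C9, C6=C7, 5α-H | C[C@@H]1C=C(O[Si](C)(C)C(C)(C)C)C[C@]2(C)C([O-])=C(C)C=C[C@@H]12.[Li+] | intermediate
9 | deconjugated enone: 9-one, C6=C7, 5α-H, C8 epimers | C[C@@H]1C=C(O[Si](C)(C)C(C)(C)C)C[C@]2(C)C(=O)C(C)C=C[C@@H]12 | intermediate
10 | trans-fused enone: 9-one, C7=C8, 5α-H, 10β-methyl, 4α-methyl, C2 TBS enol ether | C[C@@H]1C=C(O[Si](C)(C)C(C)(C)C)C[C@]2(C)C(=O)C(C)=CC[C@@H]12 | intermediate
11 | 2-(2-bromoethyl)-1,3-dioxolane | BrCCC1OCCO1 | starting material
12 | [2-(1,3-dioxolan-2-yl)ethyl]magnesium bromide | Br[Mg]CCC1OCCO1 | intermediate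
13 | tertiary allylic alcohol: 9β-OH, 9α-[2-(1,3-dioxolan-2-yl)ethyl], C7=C8 | C[C@@H]1C=C(O[Si](C)(C)C(C)(C)C)C[C@]2(C)[C@](O)(CCC3OCCO3)C(C)=CC[C@@H]12 | intermediate
14 | ring A enone: 2-one, C3=C4(methyl), 5α-H | CC1=CC(=O)C[C@]2(C)[C@](O)(CCC3OCCO3)C(C)=CC[C@@H]12 | intermediate
15 | 2β-allylic alcohol (2β,9β-diol) | CC1=C[C@@H](O)C[C@]2(C)[C@](O)(CCC3OCCO3)C(C)=CC[C@@H]12 | intermediate
16 | 2β-(tributylstannylmethyl) ether | CC1=C[C@@H](OC[Sn](CCCC)(CCCC)CCCC)C[C@]2(C)[C@](O)(CCC3OCCO3)C(C)=CC[C@@H]12 | intermediate
17 | dilithiated ether: 2β-OCH2Li, 9β-OLi | CC1=C[C@@H](OC[Li])C[C@]2(C)[C@](O[Li])(CCC3OCCO3)C(C)=CC[C@@H]12 | intermediate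
18 | 19-hydroxy-2,7-diene: 4β-CH2OH, 4α-methyl, C2=C3, 9β-OH | OC[C@@]1(C)C=CC[C@]2(C)[C@](O)(CCC3OCCO3)C(C)=CC[C@@H]12 | intermediate
19 | 9β,19-diol, ring A saturated | OC[C@@]1(C)CCC[C@]2(C)[C@](O)(CCC3OCCO3)C(C)=CC[C@@H]12 | intermediate
20 | 19-O-TBS ether of 19 | CC(C)(C)[Si](C)(C)OC[C@@]1(C)CCC[C@]2(C)[C@](O)(CCC3OCCO3)C(C)=CC[C@@H]12 | intermediate
21 | 8-en-7-one carrying the C9 side chain | CC(C)(C)[Si](C)(C)OC[C@@]1(C)CCC[C@]2(C)C(CCC3OCCO3)=C(C)C(=O)C[C@@H]12 | intermediate
22 | lithium C7(8)-enolate, 9α-H | CC(C)(C)[Si](C)(C)OC[C@@]1(C)CCC[C@]2(C)[C@@H](CCC3OCCO3)C(C)=C([O-])C[C@@H]12.[Li+] | intermediate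
23 | C7 enol triflate, 9α-H | CC(C)(C)[Si](C)(C)OC[C@@]1(C)CCC[C@]2(C)[C@@H](CCC3OCCO3)C(C)=C(OS(=O)(=O)C(F)(F)F)C[C@@H]12 | intermediate
24 | labd-7-ene core bearing the C13 dioxolane acetal and 19-OTBS | CC(C)(C)[Si](C)(C)OC[C@@]1(C)CCC[C@]2(C)[C@@H](CCC3OCCO3)C(C)=CC[C@@H]12 | intermediate
25 | C13 aldehyde | CC(C)(C)[Si](C)(C)OC[C@@]1(C)CCC[C@]2(C)[C@@H](CCC=O)C(C)=CC[C@@H]12 | intermediate
26 | terminal alkyne (C13≡C14) | CC(C)(C)[Si](C)(C)OC[C@@]1(C)CCC[C@]2(C)[C@@H](CCC#C)C(C)=CC[C@@H]12 | intermediate
27 | lithium acetylide of 26 | CC(C)(C)[Si](C)(C)OC[C@@]1(C)CCC[C@]2(C)[C@@H](CCC#C[Li])C(C)=CC[C@@H]12 | intermediate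
28 | allyl alkynoate (C13≡C14–C15) | CC(C)(C)[Si](C)(C)OC[C@@]1(C)CCC[C@]2(C)[C@@H](CCC#CC(=O)OCC=C)C(C)=CC[C@@H]12 | intermediate
29 | allyl (13Z)-enoate, 19-OTBS | CC(C)(C)[Si](C)(C)OC[C@@]1(C)CCC[C@]2(C)[C@@H](CC/C(C)=C\C(=O)OCC=C)C(C)=CC[C@@H]12 | intermediate
30 | allyl (13Z)-19-hydroxylabda-7,13-dien-15-oate | OC[C@@]1(C)CCC[C@]2(C)[C@@H](CC/C(C)=C\C(=O)OCC=C)C(C)=CC[C@@H]12 | intermediate
31 | tigloyl chloride, (E)-2-methylbut-2-enoyl chloride | C/C=C(\C)C(=O)Cl | starting material
32 | allyl (13Z)-19-tigloyloxylabda-7,13-dien-15-oate | C/C=C(\C)C(=O)OC[C@@]1(C)CCC[C@]2(C)[C@@H](CC/C(C)=C\C(=O)OCC=C)C(C)=CC[C@@H]12 | intermediate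
33 | (13Z)-19-[(E)-2-methylbut-2-enoyloxy]labda-7,13-dien-15-oic acid (CNP0249147.2) | C/C=C(\C)C(=O)OC[C@@]1(C)CCC[C@]2(C)[C@@H](CC/C(C)=C\C(=O)O)C(C)=CC[C@@H]12 | target

Total step count: 22. Longest linear sequence: 22 steps (1 to 33); 3, 11 and 31 enter as purchased.

Steps most likely to fail

Step 2. Enantio- or regiocontrol may erode if silyl transfer to triflimide opens an achiral catalytic cycle, or if part of the catalyst binds the hindered C9 carbonyl.
- The fallback sets out from 2 and 3 and comes back at 15.
- The cycloaddition would be run with BF3·OEt2, which gives the same regiochemistry in racemic form, and the racemate carried through steps 3–8.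
- Racemic 15 would be esterified at the C2 hydroxyl with (S)-O-methylmandelic acid (N,N'-dicyclohexylcarbodiimide, 4-(dimethylamino)pyridine).
- The diastereomeric esters would be separated by chromatography or crystallisation. The one derived from the desired enantiomer, the (S)-O-methylmandelate of 15 F1, would be saponified with LiOH in THF–H2O to return 15 as a single enantiomer.

Step 10. The lithiomethyl ether may be protonated or undergo a [1,2]-shift faster than it reaches the β face of C4, which is crowded by the syn-axial C10 methyl.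
- The fallback sets out from 15 and comes back at 18, and it avoids tin and carbanions.
- 15 would be heated with N,N-dimethylformamide dimethyl acetal in xylene.
- Acetal exchange at the 2β oxygen and loss of methanol give an alkoxy(dimethylamino)carbene. Its [2,3]-sigmatropic shift delivers the carbamoyl carbon suprafacially to C4 and gives the 19-(N,N-dimethyl)amide F2.
- Reduction with LiNH2BH3 in THF should then give 18.

Step 5. The reduced dienone may be protonated at C7 instead of C5 or with poor facial preference, or the C9 carbonyl may be over-reduced on quench.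
- The fallback sets out from 4, replaces steps 3–5 and comes back at 10.
- C5 would be equilibrated with DBU through the C6 enolate to the trans-fused enedione F3.
- Luche reduction (NaBH4, CeCl3·7H2O, MeOH, −78 °C) of the unhindered C6 carbonyl from the α face would give the 6β-alcohol F4.
- Acetylation (Ac2O, pyridine, 4-(dimethylamino)pyridine) would give the 6β-acetate F5.
- SmI2 in THF–MeOH would cleave the C6–O bond, which is vinylogously α to the C9 ketone, to give 9. DBU would then conjugate 9 to 10.

Further compounds
F1 | step 2 | (S)-O-methylmandelate of 15 (ester at the 2β oxygen) | CC1=C[C@@H](OC(=O)[C@@H](OC)c4ccccc4)C[C@]2(C)[C@](O)(CCC3OCCO3)C(C)=CC[C@@H]12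
F2 | step 10 | 19-(N,N-dimethyl)amide (4β-CONMe2, 4α-methyl, C2=C3, 9β-OH) | CN(C)C(=O)[C@@]1(C)C=CC[C@]2(C)[C@](O)(CCC3OCCO3)C(C)=CC[C@@H]12
F3 | step 5 | trans-fused enedione (5α-H epimer of 4) | C[C@@H]1C=C(O[Si](C)(C)C(C)(C)C)C[C@]2(C)C(=O)C(C)=CC(=O)[C@@H]12
F4 | step 5 | 6β-alcohol (9-one, C7=C8, 5α-H) | C[C@@H]1C=C(O[Si](C)(C)C(C)(C)C)C[C@]2(C)C(=O)C(C)=C[C@@H](O)[C@@H]12
F5 | step 5 | 6β-acetate of F4 | C[C@@H]1C=C(O[Si](C)(C)C(C)(C)C)C[C@]2(C)C(=O)C(C)=C[C@@H](OC(C)=O)[C@@H]12
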